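Ring B of the cis-fused octahydronaphthalene carries its C-2 oxygen and the ring-A carbon C-5 (on C-4a) on the same face. These two atoms are joined by a temporary O–C-5 bond, which turns ring B into the adduct of a 2H-pyran diene. A 4-silyloxy-2H-pyran whose C-2 bears an (E)-alkenyl chain undergoes an intramolecular Diels–Alder reaction that makes C-1–C-2 and C-4a–C-8a at once, closes ring A through the tether and fixes four stereocentres in an oxa-bridged cage. The bridge is later cut by β-elimination, which creates the C-5=C-6 alkene; a 1,4-hydroboration of a diene sets the ylidene geometry.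

Key step: step 6

Remark: locants C-1 to C-8a are those of the target decalin (C-1 CHMe, C-2 CHOAc, C-4 ylidene carbon, C-7 CHOAc); in the cage compounds (11-oxatricyclo[5.3.1.0^{3,8}]undecane numbering) these atoms are C-2, C-1, C-10, C-9, C-8, C-7, C-6, C-5, C-4, C-3 for C-1, C-2, C-3, C-4, C-4a, C-5, C-6, C-7, C-8, C-8a. Pyranone 8 is used as a mixture of epimers at its ring C-2, a centre that becomes mobile in step 6.

Step 1
Reactants: 1 (E)-pent-3-en-1-ol
Product: 2 (E)-pent-3-enal
Conditions: Dess–Martin periodinane, NaHCO3, CH2Cl2, 0 °C; the filtered solution is used at once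
Reagents that add atoms: none
Why: Buffered Dess–Martin oxidation of the homoallylic alcohol should give the β,γ-unsaturated aldehyde without moving the alkene into conjugation.

Step 2
Reactants: 3 (S)-4-benzyl-3-propanoyl-1,3-thiazolidine-2-thione; 2 (E)-pent-3-enal
Product: 4 (S)-4-benzyl-3-[(2S,3R,5E)-3-hydroxy-2-methylhept-5-enoyl]-1,3-thiazolidine-2-thione
Conditions: TiCl4 (1.05 equiv), i-Pr2NEt (1.1 equiv), N-methyl-2-pyrrolidone (1 equiv), CH2Cl2, 0 °C; then 2, −78 to 0 °C
Reagents that add atoms: none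
Why: The titanium (Z)-enolate of the thiazolidinethione imide should react through the non-chelated Zimmerman–Traxler chair (Evans-type syn aldol), which sets (2S) and (3R) under auxiliary control.

Step 3
Reactants: 4 syn-aldol adduct
Product: 5 (S)-4-benzyl-3-[(2S,3R,5E)-3-(tert-butyldimethylsilyloxy)-2-methylhept-5-enoyl]-1,3-thiazolidine-2-thione
Conditions: TBSOTf, 2,6-lutidine, CH2Cl2, 0 °C
Reagents that add atoms: tert-butyldimethylsilyl trifluoromethanesulfonate, CC(C)(C)[Si](C)(C)OS(=O)(=O)C(F)(F)F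
Why: Silylation of the secondary alcohol blocks retro-aldol cleavage and installs the group that later steers the cycloaddition.

Step 4
Reactants: 5 silylated aldol adduct
Product: 6 (2S,3R,5E)-3-(tert-butyldimethylsilyloxy)-2-methylhept-5-enal
Conditions: i-Bu2AlH (1.2 equiv), CH2Cl2, −78 °C; Rochelle salt work-up
Reagents that add atoms: none
Why: N-Acylthiazolidinethiones are reduced directly to aldehydes by i-Bu2AlH through a stable tetrahedral aluminate, and the low temperature should leave the α-stereocentre intact.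

Step 5
Reactants: 6 silyloxy aldehyde; 7 (E)-1-methoxy-3-(trimethylsilyloxy)buta-1,3-diene (Danishefsky diene)
Product: 8 2-[(2R,3R,5E)-3-(tert-butyldimethylsilyloxy)hept-5-en-2-yl]-2,3-dihydro-4H-pyran-4-one (both epimers at ring C-2)
Conditions: BF3·OEt2, CH2Cl2, −78 °C; then CF3CO2H, 0 °C
Reagents that add atoms: none
Why: The Lewis-acid-mediated hetero-Diels–Alder (Mukaiyama aldol then cyclisation) followed by acid-induced loss of methanol gives the dihydropyranone; its new centre needs no control.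

Step 6
Reactants: 8 dihydropyranone
Product: 11 5-(tert-butyldimethylsilyloxy)-2,6-dimethyl-11-oxatricyclo[5.3.1.0^{3,8}]undecan-9-one (cage ketone; 2-Me on the C-9/C-10 side, 5-OTBS and 6-Me equatorial on the chair ring C-3 to C-8), via silyloxy-2H-pyran 9 (not isolated), via cage silyl enol ether 10 (not isolated)
Conditions: TBSOTf (1.3 equiv), Et3N (3 equiv), toluene, 0 °C to rt; then BHT (cat.), 165 °C, sealed tube; then 1 M HCl, THF, 0 °C
Reagents that add atoms: none
Why: Soft enolisation at C-3 of the pyranone gives the cyclic 1-alkoxy-3-silyloxydiene 9, whose C-2 epimers interconvert through reversible oxa-6π ring opening, and 9 then undergoes a concerted, suprafacial thermal [4+2] with the tethered (E)-alkene; the closest known reaction type is the intramolecular Diels–Alder reaction of 2-silyloxycyclohexa-1,3-dienes that carry an alkenyl chain on the sp3 ring carbon (homoisotwistane and patchoulane syntheses), here in its 2H-pyran form. Ring B (C-1, C-2, C-3, C-4, C-4a, C-8a) closes as the new cyclohexene of the [4+2], and ring A (C-4a, C-5, C-6, C-7, C-8, C-8a) closes through the three-atom tether from pyran C-2 to the proximal alkene carbon, the proximal six-membered mode being favoured over the seven-membered alternative. C-2 and C-4a are tied cis by the pyran oxygen bridge, C-8a must turn its CH2 to the bridge side because ring A is fused there, and C-1 follows from the (E)-alkene (methyl anti to C-8). The absolute sense comes from the silyloxy carbon of the tether: in the chair of the forming ring A an axial OTBS would be syn-axial to both the bridge oxygen and C-1, so only the pyran epimer that places OTBS (and the neighbouring methyl of the syn aldol) equatorial should cyclise. The selectivity needed is therefore facial only, because the pyran holds a single locked s-cis diene, and intramolecularity has to make up for the unactivated dienophile; mild acid then cleaves the enol ether but not the alkyl silyl ether.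

Step 7
Reactants: 11 cage ketone
Product: 12 5-(tert-butyldimethylsilyloxy)-2,6-dimethyl-11-oxatricyclo[5.3.1.0^{3,8}]undec-9-en-9-yl trifluoromethanesulfonate (cage enol triflate)
Conditions: LiN(SiMe3)2, THF, −78 °C; then Comins' reagent, −78 to −40 °C
Reagents that add atoms: N-(5-chloropyridin-2-yl)-bis(trifluoromethanesulfonyl)imide (Comins' reagent), O=S(=O)(N(c1ccc(Cl)cn1)S(=O)(=O)C(F)(F)F)C(F)(F)F
Why: Enolisation can only go toward C-10 because C-8 is a bridgehead, and low-temperature O-triflation of the lithium enolate (as for tetrahydropyran-4-one) should outrun β-elimination of the bridging oxygen.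

Step 8
Reactants: 12 cage enol triflate; 13 2-(prop-1-en-2-yl)-4,4,5,5-tetramethyl-1,3,2-dioxaborolane
Product: 14 tert-butyl{[2,6-dimethyl-9-(prop-1-en-2-yl)-11-oxatricyclo[5.3.1.0^{3,8}]undec-9-en-5-yl]oxy}dimethylsilane (cage diene)
Conditions: Pd(PPh3)4 (5 mol%), K3PO4, 1,4-dioxane/H2O, 60 °C
Reagents that add atoms: none
Why: Suzuki–Miyaura coupling of an alkenyl triflate with an alkenylboronate should give the 2,3-disubstituted 1,3-diene without touching the silyl ether or the bridge.

Step 9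
Reactants: 14 cage diene
Product: 16 (E)-2-[5-(tert-butyldimethylsilyloxy)-2,6-dimethyl-11-oxatricyclo[5.3.1.0^{3,8}]undecan-9-ylidene]propan-1-ol (cage allylic alcohol; CH2OH cis to C-10), via allylboronate 15 (not isolated)
Conditions: Ni(cod)2 (5 mol%), PCy3 (5 mol%), pinacolborane (1.2 equiv), toluene, rt; then NaOH, H2O2, THF, 0 °C
Reagents that add atoms: hydrogen peroxide, OO
Why: Nickel-catalysed 1,4-hydroboration adds H to C-10 and boron to the terminal CH2 through the s-cis diene, so the two termini end cis on the new tetrasubstituted alkene (CH2B cis to ring CH2, methyl cis to C-8), and oxidation with retention gives the allylic alcohol; the bridgehead allylic ether cannot ionise.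

Step 10
Reactants: 16 cage allylic alcohol
Product: 17 (E)-2-[5-(tert-butyldimethylsilyloxy)-2,6-dimethyl-11-oxatricyclo[5.3.1.0^{3,8}]undecan-9-ylidene]propyl formate (cage formate)
Conditions: HCO2H (1.5 equiv), DCC (1.5 equiv), DMAP (5 mol%), CH2Cl2, 0 °C
Reagents that add atoms: formic acid, O=CO
Why: Carbodiimide (Steglich-type) formylation of the only free, primary hydroxyl should be clean and avoids a later choice between three hydroxyls.

Step 11
Reactants: 17 cage formate
Product: 18 (E)-2-[5-hydroxy-2,6-dimethyl-11-oxatricyclo[5.3.1.0^{3,8}]undecan-9-ylidene]propyl formate (cage hydroxy formate)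
Conditions: HF·pyridine, pyridine, THF, 0 °C to rt
Reagents that add atoms: none
Why: Acidic fluoride removes the secondary silyl ether under conditions that a formate ester should tolerate.

Step 12
Reactants: 18 cage hydroxy formate
Product: 20 (E)-2-[(1S,2S,4aR,8aR)-2-hydroxy-1,6-dimethyl-7-oxo-1,2,3,7,8,8a-hexahydronaphthalen-4(4aH)-ylidene]propyl formate (hydroxy enone), via cage 5-ketone 19 (not isolated)
Conditions: Dess–Martin periodinane, NaHCO3, CH2Cl2, 0 °C to rt; aqueous Na2S2O3 work-up; then DBU (0.2 equiv), CH2Cl2, 0 °C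
Reagents that add atoms: none
Why: Oxidation gives a β-alkoxy ketone whose α-hydrogen at C-6 is axial and antiperiplanar to the C-5–O bridge bond, so catalytic base should trigger E1cB (retro-oxa-Michael) opening with release of the bicyclo[2.2.2] strain, creating the C-5=C-6 enone and freeing the C-2 hydroxyl.

Step 13
Reactants: 20 hydroxy enone
Product: 21 (E)-2-[(1S,2S,4aR,7S,8aR)-2,7-dihydroxy-1,6-dimethyl-1,2,3,7,8,8a-hexahydronaphthalen-4(4aH)-ylidene]propyl formate (diol)
Conditions: (R)-2-methyl-CBS-oxazaborolidine (0.3 equiv), catecholborane (3 equiv), toluene, −78 to −40 °C; MeOH quench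
Reagents that add atoms: none
Why: Corey–Bakshi–Shibata 1,2-reduction with the (R)-catalyst should deliver hydride to the face anti to the axial C-8a–C-1 bond, which is also the face the cis-decalin leaves open, to set (7S), and the borane reagent spares the formate.

Step 14
Reactants: 21 diol
Product: 22 (E)-2-[(1S,2S,4aR,7S,8aR)-2,7-bis(acetyloxy)-1,6-dimethyl-1,2,3,7,8,8a-hexahydronaphthalen-4(4aH)-ylidene]propyl formate (CNP0262962.2)
Conditions: Ac2O, pyridine, DMAP (cat.), CH2Cl2, 0 °C to rt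
Reagents that add atoms: acetic anhydride, CC(=O)OC(C)=O
Why: Both secondary hydroxyls are acetylated in one operation under conditions that should leave the formate untouched.

Compound list
1 | (E)-pent-3-en-1-ol | C/C=C/CCO | starting material
2 | (E)-pent-3-enal | C/C=C/CC=O | intermediate
3 | (S)-4-benzyl-3-propanoyl-1,3-thiazolidine-2-thione | CCC(=O)N1[C@@H](Cc2ccccc2)CSC1=S | starting material
4 | (S)-4-benzyl-3-[(2S,3R,5E)-3-hydroxy-2-methylhept-5-enoyl]-1,3-thiazolidine-2-thione | C/C=C/C[C@@H](O)[C@H](C)C(=O)N1[C@@H](Cc2ccccc2)CSC1=S | intermediate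
5 | (S)-4-benzyl-3-[(2S,3R,5E)-3-(tert-butyldimethylsilyloxy)-2-methylhept-5-enoyl]-1,3-thiazolidine-2-thione | C/C=C/C[C@@H](O[Si](C)(C)C(C)(C)C)[C@H](C)C(=O)N1[C@@H](Cc2ccccc2)CSC1=S | intermediate
6 | (2S,3R,5E)-3-(tert-butyldimethylsilyloxy)-2-methylhept-5-enal | C/C=C/C[C@@H](O[Si](C)(C)C(C)(C)C)[C@H](C)C=O | intermediate
7 | (E)-1-methoxy-3-(trimethylsilyloxy)buta-1,3-diene | CO/C=C/C(=C)O[Si](C)(C)C | starting material
8 | 2-[(2R,3R,5E)-3-(tert-butyldimethylsilyloxy)hept-5-en-2-yl]-2,3-dihydro-4H-pyran-4-one (epimers at ring C-2) | C/C=C/C[C@@H](O[Si](C)(C)C(C)(C)C)[C@H](C)C1CC(=O)C=CO1 | intermediate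
9 | 4-(tert-butyldimethylsilyloxy)-2-[(2R,3R,5E)-3-(tert-butyldimethylsilyloxy)hept-5-en-2-yl]-2H-pyran (C-2 mobile) | C/C=C/C[C@@H](O[Si](C)(C)C(C)(C)C)[C@H](C)C1C=C(O[Si](C)(C)C(C)(C)C)C=CO1 | intermediate
10 | 5,9-bis(tert-butyldimethylsilyloxy)-2,6-dimethyl-11-oxatricyclo[5.3.1.0^{3,8}]undec-9-ene (cage silyl enol ether) | C[C@H]1[C@@H]2C[C@@H](O[Si](C)(C)C(C)(C)C)[C@H](C)[C@@H]3O[C@H]1C=C(O[Si](C)(C)C(C)(C)C)[C@H]23 | intermediate
11 | 5-(tert-butyldimethylsilyloxy)-2,6-dimethyl-11-oxatricyclo[5.3.1.0^{3,8}]undecan-9-one (cage ketone) | C[C@H]1[C@@H]2C[C@@H](O[Si](C)(C)C(C)(C)C)[C@H](C)[C@@H]3O[C@H]1CC(=O)[C@H]23 | intermediate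
12 | 5-(tert-butyldimethylsilyloxy)-2,6-dimethyl-11-oxatricyclo[5.3.1.0^{3,8}]undec-9-en-9-yl trifluoromethanesulfonate (cage enol triflate) | C[C@H]1[C@@H]2C[C@@H](O[Si](C)(C)C(C)(C)C)[C@H](C)[C@@H]3O[C@H]1C=C(OS(=O)(=O)C(F)(F)F)[C@H]23 | intermediate
13 | 2-(prop-1-en-2-yl)-4,4,5,5-tetramethyl-1,3,2-dioxaborolane | CC(=C)B1OC(C)(C)C(C)(C)O1 | starting material
14 | tert-butyl{[2,6-dimethyl-9-(prop-1-en-2-yl)-11-oxatricyclo[5.3.1.0^{3,8}]undec-9-en-5-yl]oxy}dimethylsilane (cage diene) | C[C@H]1[C@@H]2C[C@@H](O[Si](C)(C)C(C)(C)C)[C@H](C)[C@@H]3O[C@H]1C=C(C(C)=C)[C@H]23 | intermediate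
15 | 2-{(E)-2-[5-(tert-butyldimethylsilyloxy)-2,6-dimethyl-11-oxatricyclo[5.3.1.0^{3,8}]undecan-9-ylidene]propyl}-4,4,5,5-tetramethyl-1,3,2-dioxaborolane (allylboronate) | C[C@H]1[C@@H]2C[C@@H](O[Si](C)(C)C(C)(C)C)[C@H](C)[C@@H]3O[C@H]1C/C(=C(/C)CB4OC(C)(C)C(C)(C)O4)[C@H]23 | intermediate
16 | (E)-2-[5-(tert-butyldimethylsilyloxy)-2,6-dimethyl-11-oxatricyclo[5.3.1.0^{3,8}]undecan-9-ylidene]propan-1-ol (cage allylic alcohol) | C[C@H]1[C@@H]2C[C@@H](O[Si](C)(C)C(C)(C)C)[C@H](C)[C@@H]3O[C@H]1C/C(=C(/C)CO)[C@H]23 | intermediate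
17 | (E)-2-[5-(tert-butyldimethylsilyloxy)-2,6-dimethyl-11-oxatricyclo[5.3.1.0^{3,8}]undecan-9-ylidene]propyl formate (cage formate) | C[C@H]1[C@@H]2C[C@@H](O[Si](C)(C)C(C)(C)C)[C@H](C)[C@@H]3O[C@H]1C/C(=C(/C)COC=O)[C@H]23 | intermediate
18 | (E)-2-[5-hydroxy-2,6-dimethyl-11-oxatricyclo[5.3.1.0^{3,8}]undecan-9-ylidene]propyl formate (cage hydroxy formate) | C[C@H]1[C@@H]2C[C@@H](O)[C@H](C)[C@@H]3O[C@H]1C/C(=C(/C)COC=O)[C@H]23 | intermediate
19 | (E)-2-[2,6-dimethyl-5-oxo-11-oxatricyclo[5.3.1.0^{3,8}]undecan-9-ylidene]propyl formate (cage 5-ketone) | C[C@H]1[C@@H]2CC(=O)[C@H](C)[C@@H]3O[C@H]1C/C(=C(/C)COC=O)[C@H]23 | intermediate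
20 | (E)-2-[(1S,2S,4aR,8aR)-2-hydroxy-1,6-dimethyl-7-oxo-1,2,3,7,8,8a-hexahydronaphthalen-4(4aH)-ylidene]propyl formate | O=C1C[C@H]2[C@H](C)[C@@H](O)C/C(=C(/C)COC=O)[C@H]2C=C1C | intermediate
21 | (E)-2-[(1S,2S,4aR,7S,8aR)-2,7-dihydroxy-1,6-dimethyl-1,2,3,7,8,8a-hexahydronaphthalen-4(4aH)-ylidene]propyl formate | O[C@H]1C[C@H]2[C@H](C)[C@@H](O)C/C(=C(/C)COC=O)[C@H]2C=C1C | intermediate
22 | (E)-2-[(1S,2S,4aR,7S,8aR)-2,7-bis(acetyloxy)-1,6-dimethyl-1,2,3,7,8,8a-hexahydronaphthalen-4(4aH)-ylidene]propyl formate | CC(=O)O[C@H]1C[C@H]2[C@H](C)[C@@H](OC(C)=O)C/C(=C(/C)COC=O)[C@H]2C=C1C | target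

Total step count: 14. Longest linear sequence: 14 steps (from 1).

Steps most likely to fail

Step 6. The 2H-pyran may be lost by ring opening to the silyloxy dienal and irreversible alkene isomerisation or hydrogen shifts before a slow cycloaddition onto an unactivated alkene takes place. The fallback sets out from 8 and activates the dienophile. Cross-metathesis with methyl acrylate (second-generation Grubbs catalyst RuCl2(H2IMes)(PCy3)(=CHPh), CH2Cl2, 40 °C) should replace the propenyl terminus by an (E)-acrylate and give the enoate pyranone F1. Silylation as in step 6 then pairs the electron-rich diene with an electron-poor alkene, so the cycloaddition should run below 80 °C. It gives the cage ester F2, kept as its silyl enol ether, with the ester in the place of the C-1 methyl. Reduction with i-Bu2AlH gives the cage carbinol F3, TsCl/pyridine gives the cage tosylate F4, and LiBHEt3 displaces the tosylate to give 10. Compound 10 is hydrolysed with 1 M HCl in THF to rejoin the route at 11.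

Step 9. Hydride delivery to the hindered ring terminus of the 2,3-disubstituted diene may be slow, or boron may add 1,2 to the isopropenyl group. The fallback sets out from 11 and builds the ylidene by olefination instead. Horner–Wadsworth–Emmons reaction with triethyl 2-phosphonopropanoate (NaH, THF, reflux) gives the tetrasubstituted enoate as a mixture of geometric isomers. The isomer with the ester cis to the ring CH2, the cage enoate F5, is separated by chromatography and reduced with i-Bu2AlH to rejoin the route at 16.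

Step 12. The formyl group may be lost or may migrate to the freed C-2 hydroxyl during the base-mediated opening, and C-4a may epimerise through γ-deprotonation of the enone. The fallback sets out from 16 and keeps the primary oxygen masked until the end. Silylation (t-BuPh2SiCl, imidazole) gives the cage bis-silyl ether F6. HF·pyridine removes only the secondary silyl group to give the cage alcohol F7. Oxidation and DBU opening give the hydroxy enone silyl ether F8. CBS reduction gives the diol silyl ether F9, and acetylation gives the diacetate silyl ether F10. Bu4NF buffered with acetic acid gives the diacetate alcohol F11, which is formylated (HCO2H, DCC, DMAP) to rejoin the route at 22.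

Further compounds
F1 | step 6 | methyl (2E,5R,6R)-5-(tert-butyldimethylsilyloxy)-6-(4-oxo-3,4-dihydro-2H-pyran-2-yl)hept-2-enoate (enoate pyranone) | COC(=O)/C=C/C[C@@H](O[Si](C)(C)C(C)(C)C)[C@H](C)C1CC(=O)C=CO1
F2 | step 6 | methyl 5,9-bis(tert-butyldimethylsilyloxy)-6-methyl-11-oxatricyclo[5.3.1.0^{3,8}]undec-9-ene-2-carboxylate (cage ester) | COC(=O)[C@H]1[C@@H]2C[C@@H](O[Si](C)(C)C(C)(C)C)[C@H](C)[C@@H]3O[C@H]1C=C(O[Si](C)(C)C(C)(C)C)[C@H]23
F3 | step 6 | [5,9-bis(tert-butyldimethylsilyloxy)-6-methyl-11-oxatricyclo[5.3.1.0^{3,8}]undec-9-en-2-yl]methanol (cage carbinol) | OC[C@H]1[C@@H]2C[C@@H](O[Si](C)(C)C(C)(C)C)[C@H](C)[C@@H]3O[C@H]1C=C(O[Si](C)(C)C(C)(C)C)[C@H]23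
F4 | step 6 | [5,9-bis(tert-butyldimethylsilyloxy)-6-methyl-11-oxatricyclo[5.3.1.0^{3,8}]undec-9-en-2-yl]methyl 4-methylbenzenesulfonate (cage tosylate) | Cc1ccc(cc1)S(=O)(=O)OC[C@H]1[C@@H]2C[C@@H](O[Si](C)(C)C(C)(C)C)[C@H](C)[C@@H]3O[C@H]1C=C(O[Si](C)(C)C(C)(C)C)[C@H]23
F5 | step 9 | ethyl (E)-2-[5-(tert-butyldimethylsilyloxy)-2,6-dimethyl-11-oxatricyclo[5.3.1.0^{3,8}]undecan-9-ylidene]propanoate (cage enoate) | C[C@H]1[C@@H]2C[C@@H](O[Si](C)(C)C(C)(C)C)[C@H](C)[C@@H]3O[C@H]1C/C(=C(/C)C(=O)OCC)[C@H]23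
F6 | step 12 | tert-butyl{(E)-2-[5-(tert-butyldimethylsilyloxy)-2,6-dimethyl-11-oxatricyclo[5.3.1.0^{3,8}]undecan-9-ylidene]propoxy}diphenylsilane (cage bis-silyl ether) | C[C@H]1[C@@H]2C[C@@H](O[Si](C)(C)C(C)(C)C)[C@H](C)[C@@H]3O[C@H]1C/C(=C(/C)CO[Si](c4ccccc4)(c4ccccc4)C(C)(C)C)[C@H]23
F7 | step 12 | 9-[(E)-1-(tert-butyldiphenylsilyloxy)propan-2-ylidene]-2,6-dimethyl-11-oxatricyclo[5.3.1.0^{3,8}]undecan-5-ol (cage alcohol) | C[C@H]1[C@@H]2C[C@@H](O)[C@H](C)[C@@H]3O[C@H]1C/C(=C(/C)CO[Si](c4ccccc4)(c4ccccc4)C(C)(C)C)[C@H]23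
F8 | step 12 | (4aR,5E,7S,8S,8aR)-5-[1-(tert-butyldiphenylsilyloxy)propan-2-ylidene]-7-hydroxy-3,8-dimethyl-4a,5,6,7,8,8a-hexahydronaphthalen-2(1H)-one (hydroxy enone silyl ether) | O=C1C[C@H]2[C@H](C)[C@@H](O)C/C(=C(/C)CO[Si](c3ccccc3)(c3ccccc3)C(C)(C)C)[C@H]2C=C1C
F9 | step 12 | (1S,2S,4E,4aR,7S,8aR)-4-[1-(tert-butyldiphenylsilyloxy)propan-2-ylidene]-1,6-dimethyl-1,2,3,4,4a,7,8,8a-octahydronaphthalene-2,7-diol (diol silyl ether) | O[C@H]1C[C@H]2[C@H](C)[C@@H](O)C/C(=C(/C)CO[Si](c3ccccc3)(c3ccccc3)C(C)(C)C)[C@H]2C=C1C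
F10 | step 12 | (1S,2S,4E,4aR,7S,8aR)-4-[1-(tert-butyldiphenylsilyloxy)propan-2-ylidene]-1,6-dimethyl-1,2,3,4,4a,7,8,8a-octahydronaphthalene-2,7-diyl diacetate (diacetate silyl ether) | CC(=O)O[C@H]1C[C@H]2[C@H](C)[C@@H](OC(C)=O)C/C(=C(/C)CO[Si](c3ccccc3)(c3ccccc3)C(C)(C)C)[C@H]2C=C1C
F11 | step 12 | (1S,2S,4E,4aR,7S,8aR)-4-(1-hydroxypropan-2-ylidene)-1,6-dimethyl-1,2,3,4,4a,7,8,8a-octahydronaphthalene-2,7-diyl diacetate (diacetate alcohol) | CC(=O)O[C@H]1C[C@H]2[C@H](C)[C@@H](OC(C)=O)C/C(=C(/C)CO)[C@H]2C=C1C
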